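**Retrosynthetic overview**
1. No ring is formed: the only ring, the six-membered carbocycle, is bought as phloroglucinol 1 and is dearomatised, not built.
2. Key disconnection (made last): the tertiary C4–O bond of target 8 ⇒ enol carbon C4 of colupulone 7; a catalytic enantioselective oxygen transfer sets the only stereocentre (4S).
3. gem-Diprenyl C–C bond: 7 ⇒ deoxycohumulone 6 + prenyl bromide 4 (dearomatising alkylation).
4. Two aryl–prenyl C–C bonds: 6 ⇒ acylphloroglucinol 3 + two equivalents of 4.
5. Aryl–acyl C–C bond (made first): 3 ⇒ 1 + isobutyryl chloride 2.

Assumption: the target is one tautomer of a freely tautomerising β-triketone enol; its single stereocentre, the carbinol carbon, is S by CIP analysis of the given SMILES.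

**Step 1**
Reactants: 1 phloroglucinol; 2 isobutyryl chloride
Product: 3 phlorisobutyrophenone
Conditions: AlCl3 (3.5 equiv), PhNO2–CH2Cl2, 0 → 50 °C; ice/aq. HCl
Reagents that add atoms: none
Why: Friedel–Crafts C-acylation of the very electron-rich, threefold-symmetric arene gives one regioisomer, and the AlCl3-complexed, hydrogen-bonded aryl ketone is deactivated towards a second acylation.

**Step 2**
Reactants: 3 phlorisobutyrophenone; 4 prenyl bromide
Product: 6 deoxycohumulone, via 3-prenylphlorisobutyrophenone 5 (not isolated)
Conditions: prenyl bromide (2.0 equiv in total), 10% aq. KOH, 0 °C, Ar; then 2 M HCl to pH 2; chromatography, crystallisation from hexane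
Reagents that add atoms: prenyl bromide (the second equivalent of 4), CC(C)=CCBr
Why: C-alkylation of the ambident acylphloroglucinolate in water, where hydrogen bonding shields the phenolate oxygens, prenylates the two free ring CH positions one after the other with re-aromatisation each time; the slower dearomatising third alkylation is held back by the stoichiometry, so crystalline 6 can be purified before the air-sensitive triketone is made.

**Step 3**
Reactants: 6 deoxycohumulone; 4 prenyl bromide
Product: 7 colupulone
Conditions: liquid NH3–Et2O, prenyl bromide (1.1 equiv), −50 → −33 °C, Ar; evaporate NH3, aqueous work-up at pH 3 under Ar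
Reagents that add atoms: none
Why: Dearomatising enolate C-alkylation of the ammonium phenolate of 6 (ammonia is base and hydrogen-bonding solvent, favouring C- over O-alkylation) takes place at a prenyl-bearing ring carbon and not at the hindered, acyl-deactivated one, giving the achiral gem-diprenyl β-triketone.

**Step 4**
Reactants: 7 colupulone
Product: 8 (4S)-4-hydroxycolupulone (target)
Conditions: Cu(OTf)2 (10 mol%), tBu-box (11 mol%, enantiomer chosen for the configuration of 8), 2,6-lutidine (10 mol%), (±)-3-phenyl-2-(phenylsulfonyl)oxaziridine (1.2 equiv, slow addition), 4 Å MS, degassed CH2Cl2, −40 °C, Ar, dark; aq. citric acid/EDTA wash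
Reagents that add atoms: 3-phenyl-2-(phenylsulfonyl)oxaziridine, O=S(=O)(c1ccccc1)N1OC1c1ccccc1
Why: Proposed new method: catalytic enantioselective hydroxylation at the carbon adjacent to a chelated β-triketone, in which the acidic triketone unit of 7 binds the square-planar divalent copper of Cu(OTf)2/tBu-box as its enolate through O3 and the side-chain acyl oxygen (the alternative site O1 is flanked by the gem-diprenyl carbon, whose out-of-plane prenyl groups clash with the ligand), so that the electron-rich enol carbon C4 (the site at which lupulones autoxidise, whereas C2 is fully acylated and hindered) sits where the dienophile α-carbon sits in the established Cu(OTf)2/tBu-box acryloylimide quadrant model, the tert-butyl group over that quadrant blocks one face, and the electrophilic oxaziridine oxygen is delivered to the other face to give the 4S carbinol while C5 becomes a ketone; the closest known reaction type is the chiral Lewis acid-catalysed α-hydroxylation of β-keto esters with N-sulfonyl oxaziridines (Davis oxidation), which has not been shown at this remote position or on hop β-acids.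

**Compound list**
1 | phloroglucinol (benzene-1,3,5-triol) | Oc1cc(O)cc(O)c1 | starting material
2 | isobutyryl chloride (2-methylpropanoyl chloride) | CC(C)C(Cl)=O | starting material
3 | phlorisobutyrophenone, 2-methyl-1-(2,4,6-trihydroxyphenyl)propan-1-one | CC(C)C(=O)c1c(O)cc(O)cc1O | intermediate
4 | prenyl bromide (1-bromo-3-methylbut-2-ene) | CC(C)=CCBr | starting material
5 | 3-prenylphlorisobutyrophenone, 2-methyl-1-[2,4,6-trihydroxy-3-(3-methylbut-2-en-1-yl)phenyl]propan-1-one | CC(C)C(=O)c1c(O)cc(O)c(CC=C(C)C)c1O | intermediate
6 | deoxycohumulone, 2-methyl-1-[2,4,6-trihydroxy-3,5-bis(3-methylbut-2-en-1-yl)phenyl]propan-1-one | CC(C)C(=O)c1c(O)c(CC=C(C)C)c(O)c(CC=C(C)C)c1O | intermediate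
7 | colupulone, 3,5-dihydroxy-2-(2-methylpropanoyl)-4,6,6-tris(3-methylbut-2-en-1-yl)cyclohexa-2,4-dien-1-one (achiral) | CC(C)=CCC1=C(O)C(CC=C(C)C)(CC=C(C)C)C(=O)C(C(=O)C(C)C)=C1O | intermediate
8 | (4S)-3,4-dihydroxy-2-(2-methylpropanoyl)-4,6,6-tris(3-methylbut-2-en-1-yl)cyclohex-2-ene-1,5-dione | CC(C)=CCC1(CC=C(C)C)C(=O)C(C(=O)C(C)C)=C(O)[C@@](O)(CC=C(C)C)C1=O | target

**Total step count:** 4. **Longest linear sequence:** 4.

**Steps most likely to fail**

Step 4 (proposed new step). Risks:
- low enantioselectivity if both chelation modes react or the C4 prenyl chain covers the open face;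
- one-electron oxidation of the dienol by divalent copper;
- acid-induced chroman formation;
- Mannich addition to the sulfonylimine by-product;
- α-ketol ring contraction of 8 on warming or with base.

The ligand enantiomer meant is the one that gives 4S. Chiral HPLC and ECD comparison are used to check the sense.

The fallback uses known chemistry, sets out from 7 and comes back at 8. Compound 7 is converted into its dienolate with KN(SiMe3)2 (2.1 equiv) in THF at −78 °C and oxidised with the same racemic oxaziridine without any chiral catalyst (classical Davis enolate hydroxylation). Quenching at −78 °C with AcOH gives racemic 4-hydroxycolupulone F1. This is resolved by preparative chiral SFC on an amylose tris(3,5-dimethylphenylcarbamate) phase with CO2/MeOH containing 0.1% formic acid. The 4S enantiomer is 8, and the (4R)-4-hydroxycolupulone F2 is set aside.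

Step 2. Risks: mixtures of mono-, di- and triprenylated and O-prenylated products, so that 6 is obtained in modest yield.

The fallback sets out from 3 and comes back at 7, and it gives up stopping at the diprenyl stage. Compound 3 is treated with 4 (3.2 equiv) in liquid NH3–Et2O at −50 → −33 °C under Ar, so that 5 and 6 are alkylated further in the same flask and all partly prenylated material is driven on to 7 (exhaustive C-prenylation). After evaporation of NH3 and work-up at pH 3, 7 is crystallised from hexane at −20 °C under Ar. The price is a harder separation of air-sensitive 7 from tetraprenylated and O-prenylated by-products. This fallback makes no compound outside the list (F0).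

Step 3. Risks: O-prenylation, a fourth prenylation of 7 at C4, and air oxidation of 7.

The fallback sets out from 6 and comes back at 7, and it replaces the SN2 alkylation by a π-allylpalladium (Tsuji–Trost) alkylation. Prenol is treated with methyl chloroformate and pyridine in CH2Cl2 at 0 °C to give methyl prenyl carbonate F3. Compound 6 is then stirred with F3 (1.05 equiv) and Pd(PPh3)4 (5 mol%) in degassed THF at rt. Ionisation of F3 by zerovalent palladium gives the 1,1-dimethylallylpalladium cation, CO2 and methoxide, which deprotonates 6. The phenolate attacks the unsubstituted allyl terminus through carbon to give 7 without added base. Any O-prenyl ether that forms is re-ionised by the catalyst and funnelled to the C-alkylated product.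

**Further compounds**
F1 | step 4 | racemic 3,4-dihydroxy-2-(2-methylpropanoyl)-4,6,6-tris(3-methylbut-2-en-1-yl)cyclohex-2-ene-1,5-dione | CC(C)=CCC1(CC=C(C)C)C(=O)C(C(=O)C(C)C)=C(O)C(O)(CC=C(C)C)C1=O
F2 | step 4 | (4R)-3,4-dihydroxy-2-(2-methylpropanoyl)-4,6,6-tris(3-methylbut-2-en-1-yl)cyclohex-2-ene-1,5-dione | CC(C)=CCC1(CC=C(C)C)C(=O)C(C(=O)C(C)C)=C(O)[C@](O)(CC=C(C)C)C1=O
F0 | step 2 | none | none
F3 | step 3 | methyl prenyl carbonate (methyl 3-methylbut-2-en-1-yl carbonate) | COC(=O)OCC=C(C)C
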